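**Retrosynthetic overview**
- Neither angelate is made by acylating an alcohol. The C8 angelate and the C10 carbinol are disconnected together (Evans–Tishchenko) to a β-hydroxy ketone plus (Z)-2-methylbut-2-enal; this is the key step.
- The C1 angelate comes from the trans α-ketol by Mitsunobu inversion with angelic acid.
- The β-hydroxy ketone comes from a reagent-controlled boron aldol (C8–C9 bond) between a C9–C11 methyl ketone and the C8 enal, itself made by allylic oxidation of the isopropenyl group.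
- Ring stereocentres are relayed from (S)-carvone: Luche reduction, hydroxyl-directed epoxidation, oxidation, enolate hydroxylation.
- Rings: the cyclohexane is bought in (S)-carvone; the oxirane is closed in step 2; no other ring is formed.

Assumption: (S)-(+)-carvone, angelic acid and 3-hydroxy-3-methylbutan-2-one are bought; C-locants in the text follow bisabolane numbering (ring C1 = CH–O, C2 = C=O, C3 = C–CH3, C4, C5, C6 = CH bearing C7(=C14H2)–C8–C9–C10–C11).

Step 1
Reactants: 1 (S)-(+)-carvone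
Product: 2 (1S,5S)-cis-carveol [(1S,5S)-2-methyl-5-(prop-1-en-2-yl)cyclohex-2-en-1-ol]
Conditions: NaBH4, CeCl3·7H2O, MeOH, −20 °C
Reagents that add atoms: none
Why: Luche 1,2-reduction; axial hydride attack on the enone gives the pseudo-equatorial alcohol cis to the isopropenyl group (new C2 centre).

Step 2
Reactants: 2 (1S,5S)-cis-carveol
Product: 3 (1S,2S,4R,6R)-1-methyl-4-(prop-1-en-2-yl)-7-oxabicyclo[4.1.0]heptan-2-ol (OH, epoxide and isopropenyl all cis)
Conditions: VO(acac)2 (2 mol%), t-BuOOH (decane), CH2Cl2, 0 °C → rt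
Reagents that add atoms: tert-butyl hydroperoxide CC(C)(C)OO
Why: Hydroxyl-directed vanadium-catalysed epoxidation; the vanadate-bound peroxide is delivered syn to the allylic OH, setting C3 and C4 cis to the side chain, and the remote isopropenyl alkene is untouched.

Step 3
Reactants: 3 all-cis epoxy alcohol
Product: 4 (1R,4S,6R)-1-methyl-4-(prop-1-en-2-yl)-7-oxabicyclo[4.1.0]heptan-2-one (epoxide cis to isopropenyl)
Conditions: Dess–Martin periodinane, CH2Cl2, 0 °C → rt
Reagents that add atoms: none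
Why: Dess–Martin oxidation of the secondary alcohol under neutral conditions leaves the epoxide and its stereocentres untouched.

Step 4
Reactants: 4 cis-epoxy ketone
Product: 6 (1R,3R,4R,6R)-3-hydroxy-1-methyl-4-(prop-1-en-2-yl)-7-oxabicyclo[4.1.0]heptan-2-one (OH trans to isopropenyl and epoxide), via potassium enolate 5 (not isolated)
Conditions: KN(SiMe3)2, THF, −78 °C; then 2-(phenylsulfonyl)-3-phenyloxaziridine, −78 °C; AcOH quench
Reagents that add atoms: 2-(phenylsulfonyl)-3-phenyloxaziridine O=S(=O)(N1OC1c1ccccc1)c1ccccc1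
Why: Davis enolate hydroxylation; only C1 is enolisable and the oxaziridine approaches anti to the adjacent isopropenyl group and the epoxide oxygen, giving the trans (1R) ketol.

Step 5
Reactants: 6 trans α-ketol; 7 angelic acid [(2Z)-2-methylbut-2-enoic acid]
Product: 8 (1R,3S,4R,6R)-1-methyl-2-oxo-4-(prop-1-en-2-yl)-7-oxabicyclo[4.1.0]heptan-3-yl (2Z)-2-methylbut-2-enoate (ester, epoxide and isopropenyl all cis)
Conditions: PPh3, DIAD, toluene, 0 °C → rt
Reagents that add atoms: none
Why: Mitsunobu reaction; angelate displaces the alkoxyphosphonium at the α-keto carbon by SN2, inverting C1 to the cis (S) configuration, and the acid is never activated as an acyl electrophile, so the Z alkene is kept.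

Step 6
Reactants: 8 cis angelate
Product: 10 (1R,3S,4R,6R)-1-methyl-2-oxo-4-(3-oxoprop-1-en-2-yl)-7-oxabicyclo[4.1.0]heptan-3-yl (2Z)-2-methylbut-2-enoate, via allylic alcohol 9 (not isolated)
Conditions: SeO2 (0.5 equiv), t-BuOOH, salicylic acid (cat.), CH2Cl2, rt; then MnO2, CH2Cl2, rt
Reagents that add atoms: tert-butyl hydroperoxide CC(C)(C)OO
Why: Selenium dioxide allylic oxidation (ene reaction then [2,3]-shift) attacks the electron-rich isopropenyl methyl rather than the electron-poor angelate, and MnO2 allylic oxidation converges the alcohol to the enal; no stereocentre is formed.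

Step 7
Reactants: 11 3-hydroxy-3-methylbutan-2-one
Product: 12 3-methyl-3-(triethylsilyloxy)butan-2-one
Conditions: Et3SiOTf, 2,6-lutidine, CH2Cl2, 0 °C
Reagents that add atoms: triethylsilyl trifluoromethanesulfonate CC[Si](CC)(CC)OS(=O)(=O)C(F)(F)F
Why: Silylation of the tertiary alcohol masks it for boron enolate formation.

Step 8
Reactants: 12 silyloxy methyl ketone; 10 enal
Product: 14 (1R,3S,4R,6R)-4-[(3S)-3-hydroxy-6-methyl-5-oxo-6-(triethylsilyloxy)hept-1-en-2-yl]-1-methyl-2-oxo-7-oxabicyclo[4.1.0]heptan-3-yl (2Z)-2-methylbut-2-enoate, via boron enolate 13 (not isolated)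
Conditions: 12 (1.6 equiv), (+)-Ipc2BCl, Et3N, Et2O, 0 °C; then 10, −78 → −20 °C; H2O2, pH 7 buffer, MeOH, 0 °C
Reagents that add atoms: none
Why: Paterson boron aldol; the methyl-side enol diisopinocampheylborinate adds to the aldehyde (not the ring ketone) and the (+)-Ipc ligands direct si-face attack, giving the 8S carbinol, with the minor 8R diastereomer removed by chromatography.

Step 9
Reactants: 7 angelic acid
Product: 15 (2Z)-2-methylbut-2-en-1-ol
Conditions: LiAlH4, Et2O, 0 °C → rt
Reagents that add atoms: none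
Why: Hydride reduction of the unsaturated acid to the allylic alcohol does not touch the trisubstituted alkene, so the Z geometry is retained.

Step 10
Reactants: 15 (2Z)-2-methylbut-2-en-1-ol
Product: 16 (2Z)-2-methylbut-2-enal
Conditions: MnO2, pentane, 0 °C → rt, dark; filtered solution used at once
Reagents that add atoms: none
Why: Neutral MnO2 allylic oxidation gives the Z enal without the acid or base that would isomerise it to the E isomer.

Step 11
Reactants: 14 β-hydroxy ketone; 16 (2Z)-2-methylbut-2-enal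
Product: 18 target [(1R,3S,4R,6R)-4-[(3S,5S)-5,6-dihydroxy-6-methyl-3-{[(2Z)-2-methylbut-2-enoyl]oxy}hept-1-en-2-yl]-1-methyl-2-oxo-7-oxabicyclo[4.1.0]heptan-3-yl (2Z)-2-methylbut-2-enoate], via triethylsilyl ether 17 (not isolated)
Conditions: SmI2 (0.3 equiv) pre-mixed with 16 (6 equiv), THF, −10 °C; add 14; then HF·pyridine, pyridine, 0 °C → rt
Reagents that add atoms: none
Why: Proposed new method: the C8 hydroxyl forms a hemiacetal with the enal on the trivalent samarium centre (generated by letting SmI2 reduce part of the aldehyde first, so no divalent samarium meets the epoxy ketone), and its C–H is delivered intramolecularly to the C10 ketone through a chair-like six-membered transition state, giving the 8,10-anti (10S) alcohol while the hemiacetal carbon becomes the C8 angelate carbonyl with its Z alkene untouched; the closest known reaction is the Evans–Tishchenko reduction of β-hydroxy ketones with saturated or aromatic aldehydes, and fluoride then removes the silyl ether.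

**Compound list**
1 | (S)-(+)-carvone | C=C(C)[C@H]1CC=C(C)C(=O)C1 | starting material
2 | (1S,5S)-cis-carveol | C=C(C)[C@H]1CC=C(C)[C@@H](O)C1 | intermediate
3 | (1S,2S,4R,6R)-1-methyl-4-(prop-1-en-2-yl)-7-oxabicyclo[4.1.0]heptan-2-ol | C=C(C)[C@H]1C[C@H]2O[C@@]2(C)[C@@H](O)C1 | intermediate
4 | (1R,4S,6R)-1-methyl-4-(prop-1-en-2-yl)-7-oxabicyclo[4.1.0]heptan-2-one | C=C(C)[C@H]1C[C@H]2O[C@@]2(C)C(=O)C1 | intermediate
5 | potassium enolate of 4 (C1=C2 enolate) | C=C(C)[C@H]1C[C@H]2O[C@@]2(C)C([O-])=C1.[K+] | intermediate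
6 | (1R,3R,4R,6R)-3-hydroxy-1-methyl-4-(prop-1-en-2-yl)-7-oxabicyclo[4.1.0]heptan-2-one | C=C(C)[C@H]1C[C@H]2O[C@@]2(C)C(=O)[C@@H]1O | intermediate
7 | angelic acid, (2Z)-2-methylbut-2-enoic acid | C/C=C(/C)C(=O)O | starting material
8 | (1R,3S,4R,6R)-1-methyl-2-oxo-4-(prop-1-en-2-yl)-7-oxabicyclo[4.1.0]heptan-3-yl (2Z)-2-methylbut-2-enoate | C=C(C)[C@H]1C[C@H]2O[C@@]2(C)C(=O)[C@H]1OC(=O)/C(C)=C\C | intermediate
9 | allylic alcohol: (1R,3S,4R,6R)-4-(3-hydroxyprop-1-en-2-yl)-1-methyl-2-oxo-7-oxabicyclo[4.1.0]heptan-3-yl (2Z)-2-methylbut-2-enoate | C=C(CO)[C@H]1C[C@H]2O[C@@]2(C)C(=O)[C@H]1OC(=O)/C(C)=C\C | intermediate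
10 | (1R,3S,4R,6R)-1-methyl-2-oxo-4-(3-oxoprop-1-en-2-yl)-7-oxabicyclo[4.1.0]heptan-3-yl (2Z)-2-methylbut-2-enoate | C=C(C=O)[C@H]1C[C@H]2O[C@@]2(C)C(=O)[C@H]1OC(=O)/C(C)=C\C | intermediate
11 | 3-hydroxy-3-methylbutan-2-one | CC(=O)C(C)(C)O | starting material
12 | 3-methyl-3-(triethylsilyloxy)butan-2-one | CC(=O)C(C)(C)O[Si](CC)(CC)CC | intermediate
13 | boron enolate: 3-methyl-3-(triethylsilyloxy)but-1-en-2-yl bis[(+)-isopinocampheyl]borinate | C=C(OB([C@H]1C[C@H]2C[C@@H]([C@@H]1C)C2(C)C)[C@H]1C[C@H]2C[C@@H]([C@@H]1C)C2(C)C)C(C)(C)O[Si](CC)(CC)CC | intermediate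
14 | (1R,3S,4R,6R)-4-[(3S)-3-hydroxy-6-methyl-5-oxo-6-(triethylsilyloxy)hept-1-en-2-yl]-1-methyl-2-oxo-7-oxabicyclo[4.1.0]heptan-3-yl (2Z)-2-methylbut-2-enoate | C=C([C@H](CC(=O)C(C)(C)O[Si](CC)(CC)CC)O)[C@H]1C[C@H]2O[C@@]2(C)C(=O)[C@H]1OC(=O)/C(C)=C\C | intermediate
15 | (2Z)-2-methylbut-2-en-1-ol | C/C=C(/C)CO | intermediate
16 | (2Z)-2-methylbut-2-enal | C/C=C(/C)C=O | intermediate
17 | triethylsilyl ether: (8S,10S)-1,8-bis(angeloyloxy) compound with free 10-OH and 11-OSiEt3 | C=C([C@H](C[C@H](O)C(C)(C)O[Si](CC)(CC)CC)OC(=O)/C(C)=C\C)[C@H]1C[C@H]2O[C@@]2(C)C(=O)[C@H]1OC(=O)/C(C)=C\C | intermediate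
18 | CNP0127352.2, (1S,3R,4R,6R,8S,10S)-1,8-bis(angeloyloxy)-3,4-epoxy-10,11-dihydroxybisabol-7(14)-en-2-one | C=C([C@H](C[C@H](O)C(C)(C)O)OC(=O)/C(C)=C\C)[C@H]1C[C@H]2O[C@@]2(C)C(=O)[C@H]1OC(=O)/C(C)=C\C | target

**Step count**
Total steps: 11. Longest linear sequence: 8 (steps 1–6, 8 and 11, from 1).

**Steps most likely to fail**

Step 11 is the largest risk. The Z enal 16 may isomerise to the E isomer under the samarium iodide conditions, and hemiacetal formation and hydride transfer are slowed by the hindered C10 ketone. The fallback sets out from 14. Internal hydride delivery with Me4NBH(OAc)3 in MeCN/AcOH at −30 °C gives the 8,10-anti diol F4. The allylic C8 hydroxyl (the C10 hydroxyl is neopentyl-like beside C11–OSiEt3) is then acylated in toluene with the mixed anhydride F5, prepared from 7 and 2,4,6-trichlorobenzoyl chloride/Et3N. This returns to the route at 17, which HF·pyridine converts to 18.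

Step 5 may stall or give retention or elimination, because the angelate must enter on the face that carries the isopropenyl group and the epoxide. The fallback sets out from 4. Its enolate 5 is brominated with N-bromosuccinimide at −78 °C anti to the isopropenyl group to give the trans α-bromo ketone F1. Caesium angelate F2 (from 7 and Cs2CO3) displaces bromide in DMF at 0 °C with inversion, returning to the route at 8.

Step 6 may give low yield or over-oxidation on the epoxy ketone. The fallback sets out from 8. Ene-type chlorination with Ca(OCl)2 and CO2 in CH2Cl2/H2O at 0 °C gives the allylic chloride F3. Ganem oxidation with N-methylmorpholine N-oxide in MeCN converts CH2Cl to CHO, returning to the route at 10.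

Further compounds
F1 | step 5 | (1R,3R,4R,6R)-3-bromo-1-methyl-4-(prop-1-en-2-yl)-7-oxabicyclo[4.1.0]heptan-2-one | C=C(C)[C@H]1C[C@H]2O[C@@]2(C)C(=O)[C@@H]1Br
F2 | step 5 | caesium (2Z)-2-methylbut-2-enoate | [Cs+].C/C=C(/C)C(=O)[O-]
F3 | step 6 | (1R,3S,4R,6R)-4-(3-chloroprop-1-en-2-yl)-1-methyl-2-oxo-7-oxabicyclo[4.1.0]heptan-3-yl (2Z)-2-methylbut-2-enoate | C=C(CCl)[C@H]1C[C@H]2O[C@@]2(C)C(=O)[C@H]1OC(=O)/C(C)=C\C
F4 | step 11 | (1R,3S,4R,6R)-4-[(3S,5S)-3,5-dihydroxy-6-methyl-6-(triethylsilyloxy)hept-1-en-2-yl]-1-methyl-2-oxo-7-oxabicyclo[4.1.0]heptan-3-yl (2Z)-2-methylbut-2-enoate | C=C([C@H](C[C@H](O)C(C)(C)O[Si](CC)(CC)CC)O)[C@H]1C[C@H]2O[C@@]2(C)C(=O)[C@H]1OC(=O)/C(C)=C\C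
F5 | step 11 | (2Z)-2-methylbut-2-enoic 2,4,6-trichlorobenzoic anhydride | C/C=C(/C)C(=O)OC(=O)c1c(Cl)cc(Cl)cc1Cl
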